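## Structural features

The target is a 3,3a-dihydro-1-benzofuran-6(2H)-one. A six-membered carbocycle (ring A: C3a, C4, C5, C6, C7, C7a) is fused along the C3a–C7a bond to a five-membered oxygen heterocycle (ring B: O1, C2, C3, C3a, C7a). Ring A is a cross-conjugated dienone: C4=C5 carries the C5 methoxy group, and C7=C7a, which ends at O1, is a vinylogous ester. Ring B carries the 3,4,5-trimethoxyphenyl group at C2, a methyl group at C3 and the allyl group on the all-carbon quaternary centre C3a. The stereocentres C2 (R), C3 (S) and C3a (S) are contiguous; aryl and methyl are cis on ring B and the allyl group is trans to the methyl group. Fragile points are the terminal alkene (no late hydrogenation, hydroboration or Wacker-type palladium chemistry), the benzylic C2–O1 ether next to an electron-rich arene (acid can ionise it and drift the cis-2,3 pair to trans), and the base- and nucleophile-sensitive dienone. The real difficulty is twofold: the quaternary stereocentre C3a next to C3, and the cis-2,3 relationship, which in an open chain is the unlike (1R,2S) carbinol that hydride reduction of an aryl ketone does not deliver. The key step uses the fact that C3a is para to the C6 carbonyl and that O1 sits on C7a, a β-carbon of that carbonyl. With one more methoxy group on C7, ring A derives from a 4,4-disubstituted 2,6-dimethoxycyclohexa-2,5-dienone with two identical enone arms, so C3a is prochiral and becomes stereogenic only when the C2 oxygen closes ring B on one arm.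

## Logic of the disconnections

20 to 19. No skeletal bond is cut; the C7=C7a double bond is taken back to a single bond with hydrogen on both carbons. The vinylogous ester cannot be the direct outcome of a conjugate addition, but its dihydro form can. The gain is an sp3 C7a bearing O1 and H. The forward step must dehydrogenate a ketone with one enolisable position (C7) without touching the allyl group or the benzylic C2–H.

19 to 18. A C7–OMe bond is added back. With methoxy groups on both α-carbons of the C6 carbonyl, the two halves of ring A have the same origin. The gain is a symmetric ring A precursor that already holds the C5 methoxy group. The forward step must cleave the sp3 C7–O bond reductively, leave the vinylic C5–O bond and keep ring B closed.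

18 to 17. The O1–C7a bond is cut. It is the bond an intramolecular oxa-Michael addition makes, and cutting it removes ring B and the stereocentres C3a and C7a at once. The gain is a monocyclic dienone with a prochiral quaternary carbon and only two stereocentres, both in the side chain. The forward step must choose one of two diastereotopic enone arms.

17 to 14 and 15. The bond between the carbinol carbon (C2) and its arene is cut. The unlike (1R,2S) carbinol is the Felkin–Anh product of adding an aryl nucleophile to an α-branched aldehyde, whereas hydride addition to the ketone would give the like isomer. The gain is convergence: nine carbons and one stereocentre are split off. The forward step must attack the aldehyde and not the dienone, must not epimerise C3, and must be worked up before the new oxygen adds to an enone.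

14 to 13 to 11. The aldehyde is traced to a silyl-protected primary alcohol. Then the C3a–CH2 bond of the allyl group is cut and the allyl group is returned to oxygen, the reverse of a para-Claisen rearrangement. The quaternary carbon disappears into a flat arene and the only stereocentre left is C3. The forward step needs two consecutive [3,3] shifts to end on a para carbon that cannot rearomatise. The primary oxygen must be masked, because a free hydroxyl would close ring B itself.

11 to 10 to 9 to 7. After the silyl group and the reductive release of the auxiliary, the C3–CH3 bond is cut. A benzylic methyl stereocentre α to an acyl group is reliably made by auxiliary-controlled enolate methylation. The gain is an achiral arylacetyl unit. The forward step must methylate once and must not exchange the acidic α-hydrogen of 9.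

7 to 4 and 5, then 4 to 1 and 2. The N-acyl bond and the aryl O–allyl bond are cut. This leads to a commercial arylacetic acid, a commercial oxazolidinone and allyl bromide. The forward steps are an acylation and a Williamson etherification.

## Other disconnections considered

Alternative 1: The cut is the C3a–C7a bond, so ring A is made in the key step and the quaternary carbon arises in a pericyclic event. Forward, the 4-alkenyl-3-isopropoxy-4-methoxycyclobutenone A1 is heated. Four-electron ring opening gives a dienylketene, whose ketene carbon (later C7a) closes onto the fully substituted alkene terminus (later C3a) by six-electron electrocyclisation to give the cyclohexa-2,4-dienone A2.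
- In its favour: the oxygen pattern of ring A comes regiodefined from a squaric ester, and no reagent is needed. A2 also needs no reduction–reoxidation: desilylation and an acid-mediated transposition of the vinylogous ester (the C2 oxygen adds at C7a, isopropanol leaves from C6) would reach 20. On redox economy after the key step this plan is the better one.
- Against it: the linear ketene terminus carries no stereochemical information. The configuration of C3a would rest on 1,2-induction from C3 alone, in a thermal and irreversible step that no catalyst can steer. Closure onto a terminus with two carbon substituents is slow, so an intramolecular [2+2] addition of the ketene to the allyl alkene may compete. A1 also requires a geometrically defined alkenylmetal that already holds both side-chain stereocentres.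
- Comparison: both plans make one ring and the C3a stereocentre in the key step (equal), here through a C–C bond, there through a C–O bond. The chosen closure is polar, catalysed and reversible, which allows correction; this one is concerted and final. The alternative saves the two steps after the key step but should pay more than that for A1.

Alternative 2: The cut is the C3–CH3 bond, disguised as the C3–CH2 bond of a cyclopropane, so the methyl carbon comes last. Forward, CF3CO2ZnCH2I (from Et2Zn, CH2I2 and CF3CO2H) would add to the C2=C3 enol ether of the 3aH-benzofuranone A3 on the face away from the allyl group to give the cyclopropane A4. Ionisation of the C2–CH2 bond and hydride delivery to the C2 oxocarbenium ion would then unveil the methyl group and C2–H.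
- In its favour: the C3/C3a relationship is set by approach control on a rigid bicycle (methylene anti to allyl means methyl trans to allyl, as in 20). Reduction of a five-membered oxocarbenium ion anti to the C3 substituent would give the cis-2,3 pair directly. On this point, reaching cis-2,3 without an open-chain unlike carbinol, the alternative is the better of the two.
- Against it: A3 must already contain the quaternary C3a as a single enantiomer, so the main problem is moved and not solved. The C2=C3 enol ether shares O1 with the vinylogous ester and is a weak donor toward the electrophilic carbenoid, while the allyl alkene competes. A3 is a 1,5-diene and may undergo a Cope shift. The acid needed to open A4 meets a dienone and an electron-rich arene.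
- Comparison: the chosen plan carries the methyl group from step 3, which is structurally simpler. Both plans need two steps after the key step (equal). A3 is a target-like compound whose synthesis should not be shorter than that of 17.

Alternative 3: The cut is the C5–C6 bond of ring A. Forward, an N-heterocyclic carbene would add to the aliphatic aldehyde of the dialdehyde A5. The resulting acyl anion equivalent would attack the formyl carbon of the β-alkoxyacrolein on C7a and close ring A as the acyloin A6.
- In its favour: ring B with all three stereocentres is complete beforehand, and the only new stereocentre, the C6 carbinol, is oxidised away later. The key step therefore has no selectivity to deliver, and on that point it is better than the chosen plan. The conditions are mild, metal-free and compatible with the allyl group.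
- Against it: C3a must be built earlier as a stereocentre carrying an allyl group and a two-carbon aldehyde chain, two groups that differ little. This is harder than the symmetric situation of 17. The acceptor carbonyl is deactivated by O1. The carbene may instead add to the enal and expel O1, which opens ring B, or the roles of the two aldehydes may be exchanged.
- Comparison: oxidation of A6 to the diosphenol and regioselective O-methylation at C5 are two steps, equal to the chosen plan after its key step. The route to A5 should be clearly longer than that to 17.

Key step: step 9

Remark: 1, 5 and 15 are taken as commercial materials; C7 of 18 is carried as a mixture of epimers because that centre is removed in step 10.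
Remark: hydride reduction of the corresponding aryl ketone would follow the Felkin–Anh model to the like (1R*,2R*) carbinol and hence to the 2,3-trans series; the unlike (1R,2S) carbinol 17 is therefore made by adding the aryl group to aldehyde 14, where the same model leads to the required diastereomer.

## Route

Step 1
Reactants: 1 2-(4-hydroxy-3,5-dimethoxyphenyl)acetic acid; 2 allyl bromide
Product: 4 2-[4-(allyloxy)-3,5-dimethoxyphenyl]acetic acid, via allyl ester 3 (not isolated)
Conditions: 2 (2.5 equiv), K2CO3, DMF, 50 °C; then NaOH, MeOH/H2O, rt; HCl work-up
Reagents that add atoms: sodium hydroxide, [Na+].[OH-]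
Why: Williamson alkylation of the phenoxide and the carboxylate (SN2 on allyl bromide), then saponification, which cleaves only the allyl ester; the hindered aryl allyl ether is inert to hydroxide.

Step 2
Reactants: 4 2-[4-(allyloxy)-3,5-dimethoxyphenyl]acetic acid; 5 (4S)-4-benzyl-1,3-oxazolidin-2-one
Product: 7 (4S)-3-{2-[4-(allyloxy)-3,5-dimethoxyphenyl]acetyl}-4-benzyl-1,3-oxazolidin-2-one, via mixed pivalic anhydride 6 (not isolated)
Conditions: PivCl, Et3N, THF, −20 °C; then LiCl, 5, −20 °C to rt
Reagents that add atoms: none
Why: N-acylation of the oxazolidinone through the mixed pivalic anhydride with LiCl activation; attack occurs at the unhindered arylacetyl carbonyl and no strong base is needed.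

Step 3
Reactants: 7 (4S)-3-{2-[4-(allyloxy)-3,5-dimethoxyphenyl]acetyl}-4-benzyl-1,3-oxazolidin-2-one
Product: 9 (4S)-3-{(2S)-2-[4-(allyloxy)-3,5-dimethoxyphenyl]propanoyl}-4-benzyl-1,3-oxazolidin-2-one, via sodium enolate 8 (not isolated)
Conditions: NaN(SiMe3)2 (1.05 equiv), THF, −78 °C; MeI, −78 to −40 °C
Reagents that add atoms: iodomethane, CI
Why: Evans auxiliary alkylation: the chelated (Z)-enolate 8 is methylated on the face opposite the benzyl group, which should set the later C3 as (S). Base is kept near one equivalent and the quench is cold so that the acidic benzylic α-hydrogen of 9 is not exchanged.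

Step 4
Reactants: 9 (4S)-3-{(2S)-2-[4-(allyloxy)-3,5-dimethoxyphenyl]propanoyl}-4-benzyl-1,3-oxazolidin-2-one
Product: 10 (2S)-2-[4-(allyloxy)-3,5-dimethoxyphenyl]propan-1-ol
Conditions: LiBH4, MeOH (1 equiv), Et2O, 0 °C
Reagents that add atoms: none
Why: Hydride reduction of the exocyclic imide carbonyl (reductive removal of the auxiliary) gives the primary alcohol without touching the benzylic stereocentre or the allyl ether; 5 is recovered.

Step 5
Reactants: 10 (2S)-2-[4-(allyloxy)-3,5-dimethoxyphenyl]propan-1-ol
Product: 11 triethyl{(2S)-2-[4-(allyloxy)-3,5-dimethoxyphenyl]propoxy}silane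
Conditions: Et3SiCl, imidazole, CH2Cl2, 0 °C
Reagents that add atoms: chlorotriethylsilane, CC[Si](Cl)(CC)CC
Why: Silylation of the primary alcohol; a free hydroxyl at this position would be able to close ring B by itself once the dienone exists.

Step 6
Reactants: 11 triethyl{(2S)-2-[4-(allyloxy)-3,5-dimethoxyphenyl]propoxy}silane
Product: 13 4-allyl-2,6-dimethoxy-4-[(2S)-1-(triethylsilyloxy)propan-2-yl]cyclohexa-2,5-dien-1-one, via ortho-dienone 12 (not isolated)
Conditions: N,N-diethylaniline, 190 °C, sealed tube
Reagents that add atoms: none
Why: Thermal para-Claisen rearrangement: a [3,3] shift to a methoxy-bearing ortho carbon gives 12, which cannot tautomerise and passes on by a Cope shift to the substituted para carbon, where the dienone is held because that carbon has no hydrogen to lose. The two enone arms of 13 are identical, so the new quaternary carbon is not yet stereogenic and C3 is untouched.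

Step 7
Reactants: 13 4-allyl-2,6-dimethoxy-4-[(2S)-1-(triethylsilyloxy)propan-2-yl]cyclohexa-2,5-dien-1-one
Product: 14 (2S)-2-(1-allyl-3,5-dimethoxy-4-oxocyclohexa-2,5-dien-1-yl)propanal
Conditions: (COCl)2, DMSO, CH2Cl2, −78 to −40 °C; iPr2NEt, −78 to 0 °C
Reagents that add atoms: none
Why: Direct Swern oxidation of a primary triethylsilyl ether: chlorodimethylsulfonium chloride exchanges the silyl group for the alkoxysulfonium salt, which collapses to the aldehyde with base, so the free primary alcohol is never liberated. The hindered amine and a cold quench limit epimerisation of C3; 14 is used at once.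

Step 8
Reactants: 14 (2S)-2-(1-allyl-3,5-dimethoxy-4-oxocyclohexa-2,5-dien-1-yl)propanal; 15 3,4,5-trimethoxyphenylmagnesium bromide
Product: 17 4-allyl-4-[(1R,2S)-1-hydroxy-1-(3,4,5-trimethoxyphenyl)propan-2-yl]-2,6-dimethoxycyclohexa-2,5-dien-1-one, via aryltitanium triisopropoxide 16 (not isolated)
Conditions: 15, ClTi(OiPr)3, THF, −78 to −20 °C; then 14, −78 to −20 °C; cold aq. NH4Cl
Reagents that add atoms: none
Why: Aryltitanium triisopropoxides add to aldehydes in preference to ketones, so the hindered, methoxy-flanked dienone carbonyl should be left alone (chemoselective 1,2-addition). Felkin–Anh control, with the quaternary ring carbon as the large group anti to the incoming aryl, should give the unlike (1R,2S) carbinol and so set C2. Cold hydrolysis delivers 17 before its oxygen can add to an enone arm.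

Step 9
Reactants: 17 4-allyl-4-[(1R,2S)-1-hydroxy-1-(3,4,5-trimethoxyphenyl)propan-2-yl]-2,6-dimethoxycyclohexa-2,5-dien-1-one
Product: 18 (2R,3S,3aS,7aS)-3a-allyl-5,7-dimethoxy-3-methyl-2-(3,4,5-trimethoxyphenyl)-3,3a,7,7a-tetrahydro-1-benzofuran-6(2H)-one (C7 either configuration)
Conditions: quinine-derived 3,5-bis(trifluoromethyl)phenyl squaramide (10 mol%), toluene, −20 °C to rt
Reagents that add atoms: none
Why: The quinuclidine nitrogen of the catalyst acts as a general base on the C2 hydroxyl while the squaramide N–H bonds hold the dienone carbonyl and a flanking methoxy oxygen, so the oxygen adds to the β-carbon C7a of one enone arm and the enol is protonated at C7. The closest known reaction type is the organocatalytic oxa-Michael desymmetrisation of 4,4-disubstituted cyclohexa-2,5-dienones that carry a tethered alcohol. Ring B closes in the 5-exo-trig mode. C7a is controlled by the tether: the oxygen can only reach the dienone face on which the side chain stands, so the ring fusion should be cis with H7a syn to the allyl group. C3a becomes stereogenic through the choice of arm; it is controlled by the catalyst pocket together with the expected preference of the C3 methyl group to lie beside the flat C4–H of the spectator arm and not beside the allyl CH2. C7 should form as a mixture of epimers, which does not matter because that centre is removed in step 10. The selectivity needed is the discrimination of two diastereotopic enone arms; the fixed (1R,2S) side chain of 17 makes it a diastereoselection that a matched catalyst can reinforce, and the reversibility of the addition lets a kinetic error be corrected by equilibration. The α-methoxy groups lower the electrophilicity of the enones, which should keep the uncatalysed background slow at low temperature.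

Step 10
Reactants: 18 (2R,3S,3aS,7aS)-3a-allyl-5,7-dimethoxy-3-methyl-2-(3,4,5-trimethoxyphenyl)-3,3a,7,7a-tetrahydro-1-benzofuran-6(2H)-one
Product: 19 (2R,3S,3aS,7aR)-3a-allyl-5-methoxy-3-methyl-2-(3,4,5-trimethoxyphenyl)-3,3a,7,7a-tetrahydro-1-benzofuran-6(2H)-one
Conditions: SmI2 (2.5 equiv), THF/MeOH, −78 °C
Reagents that add atoms: none
Why: Reductive cleavage of an α-alkoxy ketone by SmI2: two single-electron transfers to the C6 carbonyl expel methoxide from C7 and methanol protonates the samarium enolate, while the vinylic C5–OMe bond is not aligned for cleavage. Should the enolate expel O1 instead, the hydroxy enone formed can only re-close on the now unsubstituted arm, which restores 19 with C3a unchanged.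

Step 11
Reactants: 19 (2R,3S,3aS,7aR)-3a-allyl-5-methoxy-3-methyl-2-(3,4,5-trimethoxyphenyl)-3,3a,7,7a-tetrahydro-1-benzofuran-6(2H)-one
Product: 20 (2R,3S,3aS)-3a-allyl-5-methoxy-3-methyl-2-(3,4,5-trimethoxyphenyl)-3,3a-dihydro-1-benzofuran-6(2H)-one
Conditions: 2-iodoxybenzoic acid, 4-methoxypyridine N-oxide, DMSO, rt
Reagents that add atoms: none
Why: Dehydrogenation of a ketone with 2-iodoxybenzoic acid activated by the N-oxide: C7 is the only enolisable position and C7a–H the only β-hydrogen, so the C7=C7a bond of the vinylogous ester is the only possible outcome. A metal-free oxidant is chosen because divalent palladium with oxygen, or a palladium-mediated oxidation of a silyl enol ether, could attack or cyclise onto the allyl group.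

## Compound list

1 | 2-(4-hydroxy-3,5-dimethoxyphenyl)acetic acid | COc1cc(CC(=O)O)cc(OC)c1O | starting material
2 | allyl bromide | C=CCBr | starting material
3 | allyl 2-[4-(allyloxy)-3,5-dimethoxyphenyl]acetate | COc1cc(CC(=O)OCC=C)cc(OC)c1OCC=C | intermediate (not isolated)
4 | 2-[4-(allyloxy)-3,5-dimethoxyphenyl]acetic acid | COc1cc(CC(=O)O)cc(OC)c1OCC=C | intermediate
5 | (4S)-4-benzyl-1,3-oxazolidin-2-one | O=C1N[C@@H](Cc2ccccc2)CO1 | starting material
6 | 2-[4-(allyloxy)-3,5-dimethoxyphenyl]acetic pivalic anhydride | COc1cc(CC(=O)OC(=O)C(C)(C)C)cc(OC)c1OCC=C | intermediate (not isolated)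
7 | (4S)-3-{2-[4-(allyloxy)-3,5-dimethoxyphenyl]acetyl}-4-benzyl-1,3-oxazolidin-2-one | COc1cc(CC(=O)N2[C@@H](Cc3ccccc3)COC2=O)cc(OC)c1OCC=C | intermediate
8 | sodium (Z)-enolate of 7 | [Na+].[O-]/C(=C\c1cc(OC)c(OCC=C)c(OC)c1)N1[C@@H](Cc2ccccc2)COC1=O | intermediate (not isolated)
9 | (4S)-3-{(2S)-2-[4-(allyloxy)-3,5-dimethoxyphenyl]propanoyl}-4-benzyl-1,3-oxazolidin-2-one | COc1cc(cc(OC)c1OCC=C)[C@H](C)C(=O)N1[C@@H](Cc2ccccc2)COC1=O | intermediate
10 | (2S)-2-[4-(allyloxy)-3,5-dimethoxyphenyl]propan-1-ol | COc1cc(cc(OC)c1OCC=C)[C@H](C)CO | intermediate
11 | triethyl{(2S)-2-[4-(allyloxy)-3,5-dimethoxyphenyl]propoxy}silane | COc1cc(cc(OC)c1OCC=C)[C@H](C)CO[Si](CC)(CC)CC | intermediate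
12 | 6-allyl-2,6-dimethoxy-4-[(2S)-1-(triethylsilyloxy)propan-2-yl]cyclohexa-2,4-dien-1-one (C6 either configuration) | O=C1C(OC)=CC(=CC1(OC)CC=C)[C@H](C)CO[Si](CC)(CC)CC | intermediate (not isolated)
13 | 4-allyl-2,6-dimethoxy-4-[(2S)-1-(triethylsilyloxy)propan-2-yl]cyclohexa-2,5-dien-1-one | C=CCC1(C=C(OC)C(=O)C(OC)=C1)[C@H](C)CO[Si](CC)(CC)CC | intermediate
14 | (2S)-2-(1-allyl-3,5-dimethoxy-4-oxocyclohexa-2,5-dien-1-yl)propanal | C=CCC1(C=C(OC)C(=O)C(OC)=C1)[C@H](C)C=O | intermediate
15 | 3,4,5-trimethoxyphenylmagnesium bromide | COc1cc([Mg]Br)cc(OC)c1OC | starting material
16 | (3,4,5-trimethoxyphenyl)titanium triisopropoxide | COc1cc(cc(OC)c1OC)[Ti](OC(C)C)(OC(C)C)OC(C)C | intermediate (not isolated)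
17 | 4-allyl-4-[(1R,2S)-1-hydroxy-1-(3,4,5-trimethoxyphenyl)propan-2-yl]-2,6-dimethoxycyclohexa-2,5-dien-1-one | C=CCC1(C=C(OC)C(=O)C(OC)=C1)[C@H](C)[C@@H](O)c1cc(OC)c(OC)c(OC)c1 | intermediate
18 | (2R,3S,3aS,7aS)-3a-allyl-5,7-dimethoxy-3-methyl-2-(3,4,5-trimethoxyphenyl)-3,3a,7,7a-tetrahydro-1-benzofuran-6(2H)-one (C7 either configuration) | C=CC[C@]12C=C(OC)C(=O)C(OC)[C@H]1O[C@@H](c1cc(OC)c(OC)c(OC)c1)[C@H]2C | intermediate
19 | (2R,3S,3aS,7aR)-3a-allyl-5-methoxy-3-methyl-2-(3,4,5-trimethoxyphenyl)-3,3a,7,7a-tetrahydro-1-benzofuran-6(2H)-one | C=CC[C@]12C=C(OC)C(=O)C[C@H]1O[C@@H](c1cc(OC)c(OC)c(OC)c1)[C@H]2C | intermediate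
20 | (2R,3S,3aS)-3a-allyl-5-methoxy-3-methyl-2-(3,4,5-trimethoxyphenyl)-3,3a-dihydro-1-benzofuran-6(2H)-one | C=CC[C@]12C=C(OC)C(=O)C=C1O[C@@H](c1cc(OC)c(OC)c(OC)c1)[C@H]2C | target

## Step count and least certain steps

Total step count: 11. Longest linear sequence: 11 steps (1 to 20).

Step 9 (key step). The most likely failure is poor discrimination between the two enone arms, or a mismatch between the catalyst and the C2/C3 stereocentres. The two closures differ only in whether the C3 methyl group faces the spectator arm or the allyl group, and the methoxy-deactivated enones react slowly enough for a background reaction to interfere. A first recourse within the same approach is the quinidine-derived pseudo-enantiomer of the catalyst. The fallback gives up kinetic catalyst control: 17 is closed under thermodynamic control with catalytic DBU in CH2Cl2 at rt, which should equilibrate 18 with the (3aR,7aR) diastereomer F1 through retro-oxa-Michael opening. The two are separated and F1 is resubmitted to the base until it is used up. The fallback sets out from 17 and comes back at 18.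

Step 6. The most likely failure is incomplete conversion: the aryl allyl ether, the ortho-dienone and the para-dienone interconvert by [3,3] shifts, and the product lacks the driving force of rearomatisation. The fallback drains the equilibrium. From 10, oxidation with Dess–Martin periodinane would give the aldehyde (2S)-2-[4-(allyloxy)-3,5-dimethoxyphenyl]propanal F2. Addition of 16 (made from 15 and ClTi(OiPr)3) under Felkin–Anh control, with the arene as the large group, would give the carbinol (1R,2S)-2-[4-(allyloxy)-3,5-dimethoxyphenyl]-1-(3,4,5-trimethoxyphenyl)propan-1-ol F3. F3 is then heated in N,N-diethylaniline, so that 17 is consumed by ring closure as soon as the para-Claisen shift forms it; F1, formed beside 18, is recycled as described for step 9. The fallback sets out from 10 and comes back at 18.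

Step 8. The most likely failures are competing attack on the dienone (1,2- or conjugate addition), epimerisation of C3 in 14 before the addition, or ring closure of the metal alkoxide before work-up. The fallback installs the carbinol before the quaternary carbon. From 10, the aldehyde F2 and the carbinol F3 are made as above. Silylation (Et3SiCl, imidazole) gives the triethylsilyl ether F4, the para-Claisen rearrangement gives the silyl ether of 17 F5, and HF·pyridine in THF at −20 °C releases 17. The fallback sets out from 10 and comes back at 17.

Step 11. The most likely failure is competing oxidation at the benzylic C2–H or at the electron-rich arene, or incomplete conversion. The fallback replaces the hypervalent-iodine dehydrogenation by a selenoxide elimination. From 19, LiN(SiMe3)2 and PhSeCl in THF at −78 °C would give the 7-phenylselanyl ketone F6. Oxidation with H2O2 and pyridine in CH2Cl2 at 0 °C is followed by syn-elimination toward C7a–H, the only β-hydrogen. The fallback sets out from 19 and comes back at 20.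

## Further compounds

F1 | step 9 | (2R,3S,3aR,7aR)-3a-allyl-5,7-dimethoxy-3-methyl-2-(3,4,5-trimethoxyphenyl)-3,3a,7,7a-tetrahydro-1-benzofuran-6(2H)-one (C7 either configuration) | C=CC[C@@]12C=C(OC)C(=O)C(OC)[C@@H]1O[C@@H](c1cc(OC)c(OC)c(OC)c1)[C@H]2C
F2 | step 6 | (2S)-2-[4-(allyloxy)-3,5-dimethoxyphenyl]propanal | COc1cc(cc(OC)c1OCC=C)[C@H](C)C=O
F3 | step 6 | (1R,2S)-2-[4-(allyloxy)-3,5-dimethoxyphenyl]-1-(3,4,5-trimethoxyphenyl)propan-1-ol | COc1cc(cc(OC)c1OCC=C)[C@H](C)[C@@H](O)c1cc(OC)c(OC)c(OC)c1
F4 | step 8 | triethyl{(1R,2S)-2-[4-(allyloxy)-3,5-dimethoxyphenyl]-1-(3,4,5-trimethoxyphenyl)propoxy}silane | COc1cc(cc(OC)c1OCC=C)[C@H](C)[C@@H](O[Si](CC)(CC)CC)c1cc(OC)c(OC)c(OC)c1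
F5 | step 8 | 4-allyl-2,6-dimethoxy-4-[(1R,2S)-1-(triethylsilyloxy)-1-(3,4,5-trimethoxyphenyl)propan-2-yl]cyclohexa-2,5-dien-1-one | C=CCC1(C=C(OC)C(=O)C(OC)=C1)[C@H](C)[C@@H](O[Si](CC)(CC)CC)c1cc(OC)c(OC)c(OC)c1
F6 | step 11 | (2R,3S,3aS,7aS)-3a-allyl-5-methoxy-3-methyl-7-(phenylselanyl)-2-(3,4,5-trimethoxyphenyl)-3,3a,7,7a-tetrahydro-1-benzofuran-6(2H)-one (C7 either configuration) | C=CC[C@]12C=C(OC)C(=O)C([Se]c3ccccc3)[C@H]1O[C@@H](c1cc(OC)c(OC)c(OC)c1)[C@H]2C
A1 | alternative 1 | 4-{2-allyl-(3S,4R)-4-(tert-butyldimethylsilyloxy)-3-methyl-4-(3,4,5-trimethoxyphenyl)but-1-enyl}-3-isopropoxy-4-methoxycyclobut-2-en-1-one (alkene geometry and C4 of the four-membered ring not specified) | O=C1C=C(OC(C)C)C1(OC)C=C(CC=C)[C@H](C)[C@@H](O[Si](C)(C)C(C)(C)C)c1cc(OC)c(OC)c(OC)c1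
A2 | alternative 1 | (6S)-6-allyl-6-[(1R,2S)-1-(tert-butyldimethylsilyloxy)-1-(3,4,5-trimethoxyphenyl)propan-2-yl]-3-isopropoxy-4-methoxycyclohexa-2,4-dien-1-one | C=CC[C@@]1(C=C(OC)C(OC(C)C)=CC1=O)[C@H](C)[C@@H](O[Si](C)(C)C(C)(C)C)c1cc(OC)c(OC)c(OC)c1
A3 | alternative 2 | (3aS)-3a-allyl-5-methoxy-2-(3,4,5-trimethoxyphenyl)-1-benzofuran-6(3aH)-one | C=CC[C@]12C=C(OC)C(=O)C=C1OC(c1cc(OC)c(OC)c(OC)c1)=C2
A4 | alternative 2 | cyclopropane adduct of A3 across C2 and C3 with the methylene group anti to the allyl group | C=CC[C@]12C=C(OC)C(=O)C=C1O[C@@]3(c4cc(OC)c(OC)c(OC)c4)C[C@@H]23
A5 | alternative 3 | (E)-2-[3-allyl-4-methyl-3-(2-oxoethyl)-5-(3,4,5-trimethoxyphenyl)oxolan-2-ylidene]acetaldehyde with the ring configuration of 20 | C=CC[C@]1(CC=O)/C(=C\C=O)O[C@@H](c2cc(OC)c(OC)c(OC)c2)[C@H]1C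
A6 | alternative 3 | 3a-allyl-6-hydroxy-3-methyl-2-(3,4,5-trimethoxyphenyl)-3,3a,4,6-tetrahydro-1-benzofuran-5(2H)-one with the ring B configuration of 20 (C6 either configuration) | C=CC[C@]12CC(=O)C(O)C=C1O[C@@H](c1cc(OC)c(OC)c(OC)c1)[C@H]2C
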